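**Plan**

- Retrosynthesis cuts, in order: the O–CH3 bond at C8 (selective methylation of a 5,8-hydroquinone); O1–C8a of ring C (the key bond); the C2–C3 bond of the three-carbon chain (Claisen aroylation); and C4–C4a (Friedel–Crafts acetylation).
- Enabling feature: the oxygens on C5 and C8 of ring A are para, so ring A can be carried as a 5,8-quinone. In that quinone the carbon that becomes C8a is beta to both the C4 and the C5 carbonyl and holds a methoxy leaving group.
- Forward: ring A comes from symmetric 2,6-dimethoxy-1,4-benzoquinone and ring B from 2,3-dimethoxybenzoic acid. Acetylation and a Claisen condensation join them, oxidation closes ring C, and reduction plus one methylation finish the flavone.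
- Stereochemistry: the target has no stereocentre and none is created.

Key step: step 5

Remark: the 1,3-diketones 6 and 7 are drawn as diketo tautomers although they should exist largely as chelated enols; all hydroquinones (2, 3, 6, 9) are to be handled under argon.

**Step 1**
Reactants: 1 2,6-dimethoxy-1,4-benzoquinone
Product: 2 2,6-dimethoxybenzene-1,4-diol
Conditions: Na2S2O4, EtOAc/H2O, rt
Reagents that add atoms: none
Why: Dithionite reduction of a 1,4-benzoquinone to its hydroquinone is fast in a two-phase system and leaves the methyl ethers untouched.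

**Step 2**
Reactants: 2 2,6-dimethoxybenzene-1,4-diol
Product: 3 1-(3,6-dihydroxy-2,4-dimethoxyphenyl)ethanone
Conditions: AcOH, BF3·OEt2, 90 °C, Ar; then aq. NaOAc
Reagents that add atoms: acetic acid, CC(=O)O
Why: Friedel–Crafts C-acetylation of an electron-rich hydroquinone with the BF3/acetic acid system (O-acetate and Fries-type shift included) is standard, and since the two free ring positions of 2 are equivalent by symmetry only one chelated ortho-hydroxy ketone can form.

**Step 3**
Reactants: 4 2,3-dimethoxybenzoic acid
Product: 5 2,3-dimethoxybenzoyl chloride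
Conditions: (COCl)2, N,N-dimethylformamide (cat.), CH2Cl2, 0 °C to rt
Reagents that add atoms: oxalyl chloride, O=C(Cl)C(=O)Cl
Why: Standard acid chloride formation through the chloroiminium catalyst, to which the aryl methyl ethers are inert.

**Step 4**
Reactants: 3 1-(3,6-dihydroxy-2,4-dimethoxyphenyl)ethanone; 5 2,3-dimethoxybenzoyl chloride
Product: 6 1-(3,6-dihydroxy-2,4-dimethoxyphenyl)-3-(2,3-dimethoxyphenyl)propane-1,3-dione
Conditions: LiN(SiMe3)2 (4.2 equiv), THF, −78 to −10 °C, Ar; then 5 (1.0 equiv), −78 °C to rt; cold 1 M HCl to pH 4
Reagents that add atoms: none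
Why: Crossed Claisen condensation of the phenoxide/enolate trianion of 3, whose enolate carbon is the most reactive site toward the aroyl chloride while the fourth equivalent of base deprotonates the diketone as it forms, is well established for polyhydroxyacetophenones, and any ortho O-aroylation would converge on 6 by Baker–Venkataraman shift.

**Step 5**
Reactants: 6 1-(3,6-dihydroxy-2,4-dimethoxyphenyl)-3-(2,3-dimethoxyphenyl)propane-1,3-dione
Product: 8 2-(2,3-dimethoxyphenyl)-7-methoxy-4H-chromene-4,5,8-trione, via acylquinone 7 (not isolated)
Conditions: Ag2O (3 equiv), Na2SO4, CH2Cl2 (0.01 M), rt, dark, Ar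
Reagents that add atoms: none
Why: Proposed new method: Ag2O should dehydrogenate the hydroquinone of 6 to the 2-acylquinone 7, whose methoxy-bearing ring carbon next to the acyl group (the future C8a) is a vinylogous ester carbon lying beta to both the side-chain ketone (future C4) and the neighbouring quinone carbonyl (future C5). The oxygen on the aryl-bearing carbon of the diketone (as enol or silver enolate) is expected to add to that carbon, and the quinone enolate so formed to expel methoxide, an addition-elimination that forges O1–C8a and delivers 8 without change of oxidation level. The closest known reaction types are the replacement of the methoxy group of 2-methoxy-1,4-benzoquinones by oxygen and nitrogen nucleophiles, the conjugate addition of nucleophiles at C3 of 2-acyl-1,4-benzoquinones and the cyclodehydration of 2-hydroxyphenyl 1,3-diketones to flavones; their combination in one ring closure is untested. Ring C closes in a 6-endo-trig mode, driven by formation of the 4-pyranone, and no stereocentre is created. The step needs closure at C8a instead of closure through the C5 oxygen (which would lead to the 5,6,7-oxygenated isomer), and this is secured by oxidising before the diketone ever meets acid: in 7 the C5 oxygen is a carbonyl and no longer a nucleophile, the methoxy carbon beside the acyl group is the only leaving-group-bearing site the enol oxygen can reach through a six-membered transition state, and the central carbon of the diketone is too close to reach it. High dilution is meant to suppress intermolecular Michael addition of the enol to a second quinone.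

**Step 6**
Reactants: 8 2-(2,3-dimethoxyphenyl)-7-methoxy-4H-chromene-4,5,8-trione
Product: 9 2-(2,3-dimethoxyphenyl)-5,8-dihydroxy-7-methoxy-4H-chromen-4-one
Conditions: Na2S2O4, THF/H2O, rt, Ar
Reagents that add atoms: none
Why: Dithionite reduction of a flavone-5,8-quinone to the 5,8-dihydroxyflavone is the usual way to handle such quinones, and the pyranone and the aryl ethers are not reduced.

**Step 7**
Reactants: 9 2-(2,3-dimethoxyphenyl)-5,8-dihydroxy-7-methoxy-4H-chromen-4-one
Product: 10 5-hydroxy-2',3',7,8-tetramethoxyflavone, i.e. 2-(2,3-dimethoxyphenyl)-5-hydroxy-7,8-dimethoxy-4H-chromen-4-one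
Conditions: Me2SO4 (1.05 equiv), K2CO3, acetone, reflux, Ar
Reagents that add atoms: dimethyl sulfate, COS(=O)(=O)OC
Why: Williamson methylation with one equivalent of Me2SO4 should go to the C8 phenol, because the C5 hydroxyl is locked in a hydrogen bond to the C4 carbonyl and is far less nucleophilic, as in the standard partial methylation of 5,8-dihydroxyflavones.

**Compound list**

1 | 2,6-dimethoxy-1,4-benzoquinone | COC1=CC(=O)C=C(OC)C1=O | starting material
2 | 2,6-dimethoxybenzene-1,4-diol | COc1cc(O)cc(OC)c1O | intermediate
3 | 1-(3,6-dihydroxy-2,4-dimethoxyphenyl)ethanone | CC(=O)c1c(O)cc(OC)c(O)c1OC | intermediate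
4 | 2,3-dimethoxybenzoic acid | COc1cccc(C(=O)O)c1OC | starting material
5 | 2,3-dimethoxybenzoyl chloride | COc1cccc(C(=O)Cl)c1OC | intermediate
6 | 1-(3,6-dihydroxy-2,4-dimethoxyphenyl)-3-(2,3-dimethoxyphenyl)propane-1,3-dione | COc1cc(O)c(C(=O)CC(=O)c2cccc(OC)c2OC)c(OC)c1O | intermediate
7 | 2-[3-(2,3-dimethoxyphenyl)-3-oxopropanoyl]-3,5-dimethoxy-1,4-benzoquinone | COC1=CC(=O)C(C(=O)CC(=O)c2cccc(OC)c2OC)=C(OC)C1=O | intermediate
8 | 2-(2,3-dimethoxyphenyl)-7-methoxy-4H-chromene-4,5,8-trione | COC1=CC(=O)C2=C(OC(=CC2=O)c3cccc(OC)c3OC)C1=O | intermediate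
9 | 2-(2,3-dimethoxyphenyl)-5,8-dihydroxy-7-methoxy-4H-chromen-4-one | COc1cc(O)c2c(=O)cc(-c3cccc(OC)c3OC)oc2c1O | intermediate
10 | 5-hydroxy-2',3',7,8-tetramethoxyflavone | COc1cccc(-c2cc(=O)c3c(O)cc(OC)c(OC)c3o2)c1OC | target

**Step count**

Total step count: 7. Longest linear sequence: 6 steps (1 → 2 → 3 → 6 → 8 → 9 → 10, steps 1, 2, 4, 5, 6 and 7); step 3 prepares the acid chloride on the side.

**Steps most likely to fail**

1. Step 5 (proposed new method). The acylquinone may be consumed by intermolecular Michael addition or polymerisation faster than the enol oxygen closes ring C, or the closure may stall at the open quinone. The fallback uses known chemistry and brings in the C8 oxygen after ring C is built. It sets out from acid chloride 5 and comes back to the route at 9.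
   - Commercial 1-(2,6-dihydroxy-4-methoxyphenyl)ethanone (CC(=O)c1c(O)cc(OC)cc1O) is converted into its polyanion with LiN(SiMe3)2 in THF at −78 °C and C-aroylated with 5. This should give 1-(2,6-dihydroxy-4-methoxyphenyl)-3-(2,3-dimethoxyphenyl)propane-1,3-dione F1.
   - Cyclodehydration with H2SO4 (cat.) in AcOH at 95 °C can give only one flavone, since the two ortho hydroxyls are equivalent: 2-(2,3-dimethoxyphenyl)-5-hydroxy-7-methoxy-4H-chromen-4-one F2.
   - Elbs persulfate oxidation (K2S2O8, aq. KOH/pyridine, rt) should place a sulfate para to the C5 hydroxyl, giving potassium 2-(2,3-dimethoxyphenyl)-5-hydroxy-7-methoxy-4-oxo-4H-chromen-8-yl sulfate F3.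
   - Hydrolysis of F3 with hot dilute HCl in the presence of Na2SO3 should give 9, which then enters step 7.

2. Step 4. O-aroylation of the unchelated phenoxide may compete with C-aroylation of the enolate, and the hydroquinone polyanion may be air-oxidised. The fallback moves the acyl group within the molecule instead; it sets out from 3 and 5 and comes back at 6.
   - Both phenols of 3 are esterified with 5 (2.2 equiv) in pyridine with 4-(dimethylamino)pyridine (cat.), giving 2-acetyl-3,5-dimethoxy-1,4-phenylene bis(2,3-dimethoxybenzoate) F4.
   - Baker–Venkataraman rearrangement with powdered KOH in pyridine at 50 °C shifts the ortho aroyl group to carbon, giving 3-[3-(2,3-dimethoxyphenyl)-3-oxopropanoyl]-4-hydroxy-2,6-dimethoxyphenyl 2,3-dimethoxybenzoate F5.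
   - Saponification of the remaining aryl ester with LiOH in THF/MeOH/H2O under argon, followed by cold acidification, should give 6.

3. Step 7. Methylation may also reach the chelated C5 hydroxyl, or the hydroquinone may be re-oxidised to the quinone under base before it is alkylated. The fallback gives up selective alkylation for selective dealkylation; it sets out from 9 and comes back at 10.
   - Exhaustive methylation with excess Me2SO4 and K2CO3 in refluxing acetone should give 2-(2,3-dimethoxyphenyl)-5,7,8-trimethoxy-4H-chromen-4-one F6.
   - BCl3 (1.1 equiv) in CH2Cl2 at −78 to 0 °C should cleave only the C5 methyl ether peri to the C4 carbonyl, through the boron chelate, and give 10.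

**Further compounds**

F1 | step 5 | 1-(2,6-dihydroxy-4-methoxyphenyl)-3-(2,3-dimethoxyphenyl)propane-1,3-dione | COc1cc(O)c(C(=O)CC(=O)c2cccc(OC)c2OC)c(O)c1
F2 | step 5 | 2-(2,3-dimethoxyphenyl)-5-hydroxy-7-methoxy-4H-chromen-4-one | COc1cc(O)c2c(=O)cc(-c3cccc(OC)c3OC)oc2c1
F3 | step 5 | potassium 2-(2,3-dimethoxyphenyl)-5-hydroxy-7-methoxy-4-oxo-4H-chromen-8-yl sulfate | COc1cc(O)c2c(=O)cc(-c3cccc(OC)c3OC)oc2c1OS(=O)(=O)[O-].[K+]
F4 | step 4 | 2-acetyl-3,5-dimethoxy-1,4-phenylene bis(2,3-dimethoxybenzoate) | CC(=O)c1c(OC(=O)c2cccc(OC)c2OC)cc(OC)c(OC(=O)c2cccc(OC)c2OC)c1OC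
F5 | step 4 | 3-[3-(2,3-dimethoxyphenyl)-3-oxopropanoyl]-4-hydroxy-2,6-dimethoxyphenyl 2,3-dimethoxybenzoate | COc1cc(O)c(C(=O)CC(=O)c2cccc(OC)c2OC)c(OC)c1OC(=O)c1cccc(OC)c1OC
F6 | step 7 | 2-(2,3-dimethoxyphenyl)-5,7,8-trimethoxy-4H-chromen-4-one | COc1cccc(-c2cc(=O)c3c(OC)cc(OC)c(OC)c3o2)c1OC
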